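The impurity was the first thing I looked at in this flask, since it reacts with the initiator too.

free monomer 2.0 M; initiator 0.5 mol%; impurity 1.3 mM; time 3.0 h

    free monomer + initiator → living end + monomer in chains (k1 = 5.4 × 10⁻⁴ M⁻¹ s⁻¹)
    free monomer + living end → monomer in chains + living end, rate k2*[living end]*[free monomer] (k2 = 0.042 M⁻¹ s⁻¹)
    initiator + impurity → spent initiator A (k3 = 4.7 M⁻¹ s⁻¹)
    initiator + monomer in chains → spent initiator B (k4 = 2.5 × 10⁻⁴ M⁻¹ s⁻¹)

- the average divides the monomer in chains by the number of chains begun, living and dead together
- run time (flask): 3.0 h

1. average number of monomer units in a chain (chains begun, living or dead) at 3.0 h
2. part of the free monomer that has reacted at 3.0 h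

I turned the constants into times at the charged amounts. On the first rung, the impurity's time against the initiator was 21.3 s, much shorter than the 15.4 min of the initiator against free monomer. So I let the impurity take its own amount first, 13.0% of the initiator charge, and called the remainder the working share, 87.0%.

The next rung was the quantity I carried, the chain clock: one over k2 times the living ends that the working share gives, 45.6 min. Because the initiator's time was shorter than this clock, I treated free monomer as falling pseudo-first-order once the living ends had formed. Starting the clock one initiator time late, the run held 3.61 clock periods, so I reckoned 97.3% reacted. Setting the chains begun equal to the working share, I estimated a length of 224.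

The forecast gave 242 and 96.4%, on the grounds of “a monomer lifetime of about 50 minutes”; its length stood above mine.

The flask gave 242 and 96.4%; after my 3.61 clock periods, at 3.00 h, it held 3.6% of its free monomer, where I had reckoned 2.70%. At 3.00 h its living ends came to 79.5% of the initiator charge, below the working share. For a neighbour flask, charged with impurity worth 52.0% of the initiator, I reckoned a working share of 48.0% and a clock of 82.7 min, which gave 86.3% reacted. That neighbour flask reached 85.2% reacted.

(The numbers of this flask belong to no real substance; the rest is arithmetic.)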